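The numbers in the tables come from a simulation for an exercise; the scatter is artificial.

South and north took the same electrophile charge as the beta and gamma runs. They differed from those runs in the amount of nucleophile, 0.800 equiv and 1.20 equiv, and in running to 20 h, while the readings stopped at 10.0 h.

common to all: electrophile 12 mM

| run | nucleophile | remark | time |
|---|---|---|---|
| beta | 0.99 equiv | run made earlier |  |
| gamma | 1.8 equiv | run made earlier |  |
| south | 0.800 equiv |  | 20 h |
| north | 1.20 equiv |  | 20 h |

| run | time / h | electrophile / % | target / % |
|---|---|---|---|
| beta | 0.500 | 90 | 9 |
| beta | 1.50 | 79 | 18 |
| beta | 3.00 | 68 | 25 |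
| beta | 4.00 | 64 | 29 |
| beta | 6.00 | 54 | 32 |
| beta | 8.00 | 46 | 34 |
| beta | 10.0 | 44 | 38 |
| gamma | 0.500 | 86 | 13 |
| gamma | 1.50 | 66 | 26 |
| gamma | 3.00 | 48 | 35 |
| gamma | 4.00 | 41 | 43 |
| gamma | 6.00 | 32 | 48 |
| gamma | 8.00 | 26 | 49 |
| gamma | 10.0 | 20 | 54 |

(readings scatter by 1.5 percentage points)



- part of the electrophile that has reacted at the end, south
- part of the electrophile that has reacted at the end, north
- what raising the equivalents of nucleophile from its lowest to its highest value here does to the part of the electrophile that has reacted (changes below 5 percentage points count as none) (it falls / it rises / no change)

I needed a number that crosses charges. At 10.0 h I took the natural log of electrophile charged over electrophile left, per equivalent of nucleophile charged: the beta run read 0.829 and the gamma run 0.894, although gamma held twice the nucleophile. So I used their mean, 0.862.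

My first way took the shrinking gain. From 4.00 h to 8.00 h the log grew by a mean fraction of 0.625 of what it had reached by 4.00 h. If the rate falls by a steady factor, doubling the time from 10.0 h adds a fraction 0.309. That gave 1.13 as the reach at 20 h, the log of charged over left electrophile per equivalent of nucleophile. That put my estimate for south at 59.4% and for north at 74.2%.

My second way carried the last gain straight on. The mean reading from 8.00 h to 10.0 h was 0.0953, which gave a reach of 1.34, higher than the first, and south 65.7%. The line cheated: it held steady a rate that the same readings showed falling, so I kept the first way.

The forecast said 58% for south and 76% for north, a little off my figures, with the trend it rises, reasoning “so both runs nearly stall”.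

The flasks gave 55.6% in south and 74.5% in north. On the trend, it rises, by 19 percentage points, and the main reason for that gap between north and south is the difference in equivalents of nucleophile.

    nucleophile + acid set free ⇌ protonated nucleophile, settled at all times (K = 1400 M⁻¹)
    target ⇌ isomer of the product (K = 0.440, k = 1.80 h⁻¹)
    electrophile + nucleophile → acid set free + target (k = 18.0 M⁻¹ h⁻¹)
    acid set free → by-product carried off (k = 7.90 h⁻¹)
    nucleophile ⇌ dormant form (K = 1.90, k = 0.0940 h⁻¹)

South's reach came out at 1.02. The slowing there was due in part to nucleophile running short: south, with nucleophile as limiting reagent, kept 7.5% of it against 44% of its electrophile, and without that shortage it reached 96.8%. The isomer of the product stood at 17.0% in south yet moved the conversion by nothing. For the neighbour of north with 0.720 equiv of nucleophile, all else as in north, my reach gives 55.6% and south's gives 51.9%; that flask gave 51.0%.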